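**Plan**
1. Retrosynthetic cuts: the gallate ester at O3'; in ring C of the upper unit the O1–C2 ether bond and the C2–aryl (ring B) bond; then, together, C3–C4 and O1–C2(acyl) of a dihydrocoumarin; last the C4–C6' bond, traced back to an aryl-metal and an aldehyde.
2. Feature used: C4 is benzylic to ring A and O1 sits ortho to it, so O1–C8a–C4a–C4 can be written as an o-quinone methide carrying ring D on C4, and C2–C3(O) is a glycolic acid unit.
3. Forward: (−)-epicatechin is benzylated and silylated, brominated at C8' (a block that stays to the end) and iodinated at C6'. The C6' arylmagnesium adds to 2,4-bis(benzyloxy)-6-hydroxybenzaldehyde (C4–C6'), and the carbinol is exchanged for a sulfone.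
4. Ring C closes first as a lactone when the isothiourea-bound enolate of benzyloxyacetic acid meets the quinone methide (C3–C4, O1–C2). It is reopened as a Weinreb amide, ring B enters as a Grignard reagent, and ring C closes again as the flavan by chelation-controlled reduction and Mitsunobu etherification. Desilylation, galloylation at O3' and hydrogenolysis finish.
5. Stereochemistry: C2' and C3' come from (−)-epicatechin; C4 from the catalyst-controlled enolate–methide addition; C3 from the catalyst, then held trans to C4 by equilibration; C2 from chelation-controlled hydride delivery (1,2-anti) followed by SN2 inversion (2,3-cis).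

Key step: step 8

**Remarks before the steps**
- Numbering: flavan numbering. The upper (epiafzelechin) unit is unprimed, with rings A (benzo), C (pyran) and B (4-hydroxyphenyl). The lower (galloylated epicatechin) unit is primed, with rings D (benzo), F (pyran) and E (catechol).
- Fl stands for the protected lower unit bound through C6': (2R,3R)-8-bromo-5,7-bis(benzyloxy)-2-[3,4-bis(benzyloxy)phenyl]-3-[(tert-butyldimethylsilyl)oxy]chroman-6-yl.
- Descriptor note: while C8' carries bromine, ring D outranks ring A at C4. The centre that is 4S in the target is therefore written R in compounds 15, 16, 19–22 and 24, with no change in space.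
- Assumption: the enolate is taken to add to the quinone methide with the anti (3,4-trans) topicity usual for isothiourea-bound Z-enolates; whether the addition proves anti- or syn-selective, the catalyst enantiomer that delivers 4R in 15 is used, because C3 is equilibrated afterwards and only C4 must be set in the bond formation.
- 3,4,5-Tris(benzyloxy)benzoic acid (23) is taken as a commercial compound.

**Route**

Step 1
Reactants: 1 (−)-epicatechin
Product: 2 5,7-di-O-benzyl-E-ring-3,4-di-O-benzyl-(−)-epicatechin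
Conditions: BnBr (4.4 equiv), K2CO3, DMF, 0 °C → rt
Reagents that add atoms: benzyl bromide, BrCc1ccccc1
Why: Williamson etherification under K2CO3 alkylates the four phenols, which are far more acidic than the C3' alcohol, so the secondary hydroxyl stays free and C2' and C3' are not touched.

Step 2
Reactants: 2 tetra-O-benzyl-(−)-epicatechin
Product: 3 3'-O-TBS ether of 2
Conditions: TBSCl, imidazole, DMF, rt
Reagents that add atoms: tert-butyldimethylsilyl chloride, CC(C)(C)[Si](C)(C)Cl
Why: Imidazole-promoted silylation of the one remaining hydroxyl gives a silyl ether that should survive every later organometallic, acidic and basic step until fluoride is applied.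

Step 3
Reactants: 3 3'-O-TBS tetra-O-benzyl-epicatechin
Product: 4 8'-bromo derivative of 3
Conditions: NBS, CH2Cl2, −78 °C → 0 °C
Reagents that add atoms: N-bromosuccinimide, O=C1CCC(=O)N1Br
Why: Electrophilic aromatic bromination of the phloroglucinol-type ring D goes first to C8', the more accessible of its two free positions in 5,7-di-O-benzyl flavans, so the bromine blocks C8' and leaves C6' as the only site for the next substitution.

Step 4
Reactants: 4 8'-bromide
Product: 5 8'-bromo-6'-iodo derivative (Fl–I)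
Conditions: NIS, TFA (10 mol%), MeCN/CH2Cl2, 0 °C → rt, dark
Reagents that add atoms: N-iodosuccinimide, O=C1CCC(=O)N1I
Why: Electrophilic aromatic iodination can now only take the remaining ring-D position C6', which is activated by O5', O7' and O1', whereas ring E with two donors is far less reactive.

Step 5
Reactants: 6 2,4,6-trihydroxybenzaldehyde
Product: 7 2,4-bis(benzyloxy)-6-hydroxybenzaldehyde
Conditions: BnBr (2.1 equiv), K2CO3, DMF, rt
Reagents that add atoms: benzyl bromide, BrCc1ccccc1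
Why: Williamson etherification takes the para hydroxyl and one ortho hydroxyl, after which the last hydroxyl is held in a hydrogen bond to the formyl group and resists alkylation.

Step 6
Reactants: 5 Fl–I; 7 2,4-bis(benzyloxy)-6-hydroxybenzaldehyde
Product: 10 Fl–CH(OH)–[2-hydroxy-4,6-bis(benzyloxy)phenyl] carbinol (both epimers at the carbinol carbon), via sodium 3,5-bis(benzyloxy)-2-formylphenolate 8 (not isolated), via lower-unit C6'-arylmagnesium chloride 9 (not isolated)
Conditions: 7, NaH, THF, 0 °C; 5, iPrMgCl·LiCl, THF, −20 °C; arylmagnesium added to the phenolate, −20 °C → rt; aq. NH4Cl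
Reagents that add atoms: none
Why: Iodine–magnesium exchange occurs at the C–I bond much faster than at the C–Br bond, and the arylmagnesium then adds to the formyl group (Grignard addition) of the aldehyde whose acidic phenol has been removed beforehand as the sodium salt; the configuration of the new carbinol carbon is irrelevant because it becomes trigonal in step 8.

Step 7
Reactants: 10 diaryl carbinol
Product: 11 3,5-bis(benzyloxy)-2-[Fl(4-methylbenzenesulfonyl)methyl]phenol (both epimers)
Conditions: p-TolSO2H (1.5 equiv), CH2Cl2, 0 °C → rt; used after filtration through a short pad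
Reagents that add atoms: p-toluenesulfinic acid, Cc1ccc(cc1)S(=O)O
Why: The carbinol ionises under mild acid to a diarylmethyl cation stabilised by six oxygen donors (the protonated o-quinone methide), and sulfinate captures it at sulfur in an SN1 substitution to give the sulfone, whose two epimers serve equally.

Step 8
Reactants: 11 sulfone; 12 benzyloxyacetic acid
Product: 15 trans-3,5,7-tris(benzyloxy)-4-Fl-3,4-dihydrocoumarin (3R,4R), via benzyloxyacetic pivalic anhydride 13 (not isolated), via ring-D-substituted o-quinone methide 14 (not isolated)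
Conditions: 12, t-BuCOCl, iPr2NEt, CH2Cl2, 0 °C; added slowly to 11, HyperBTM (20 mol%, enantiomer selected for the drawn configuration), iPr2NEt, CH2Cl2, 0 °C → rt; then DBU (20 mol%), rt
Reagents that add atoms: none
Why: iPr2NEt strips p-toluenesulfinate from the phenoxide of 11 to give o-quinone methide 14 (O1=C8a–C4a=C4), while the isothiourea is acylated by anhydride 13 and deprotonated by pivalate to a Z ammonium enolate held flat by a 1,5-O···S contact; the enolate carbon C3 adds to C4 (Michael addition) and the freed phenoxide O1 attacks the acyl ammonium carbon C2, 6-exo-trig, closing ring C as the lactone and releasing the catalyst. The closest known reaction is the isothiourea-catalysed formal [4+2] (Michael addition–lactonisation) of ammonium enolates with o-quinone methides made in situ from 2-(1-tosylalkyl)phenols, which gives 3,4-disubstituted dihydrocoumarins. C3 is set by the catalyst, whose pseudo-axial phenyl group covers the Si face of the enolate carbon so that C4 bonds to the Re face (3R), and it is then held trans to the C4 aryl group by DBU equilibration of the acidic lactone α-position, the 3,4-trans-diaxial arrangement keeping ring D clear of the C5 benzyloxy group. C4 is set in the same bond formation by the anti topicity of the enolate–acceptor approach under the catalyst, since the remote stereocentres of the lower unit make the two faces of 14 diastereotopic but hardly bias them. The step needs C-alkylation at C4 rather than O-acylation of the phenol, and attack on one face of a crowded methide; the first should be secured because the electron-rich sulfone ionises quickly and C4 is the only electrophilic carbon of 14, the second rests on catalyst control and is the main risk.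

Step 9
Reactants: 15 trans-lactone
Product: 16 (2R,3R)-2-(benzyloxy)-3-[2-hydroxy-4,6-bis(benzyloxy)phenyl]-3-Fl-N-methoxy-N-methylpropanamide
Conditions: MeNH(OMe)·HCl (3 equiv), iPrMgCl (6 equiv), THF, −20 °C → 0 °C; aq. NH4Cl
Reagents that add atoms: N,O-dimethylhydroxylamine hydrochloride, CNOC.Cl
Why: The lactone is an aryl ester and therefore an acylating agent, so aminolysis by the magnesium amide of N,O-dimethylhydroxylamine at low temperature should open it to the Weinreb amide and the free O1 phenol without enolising C3.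

Step 10
Reactants: 16 Weinreb amide; 17 1-(benzyloxy)-4-bromobenzene
Product: 19 (2R,3R)-2-(benzyloxy)-1-[4-(benzyloxy)phenyl]-3-[2-hydroxy-4,6-bis(benzyloxy)phenyl]-3-Fl-propan-1-one, via 4-(benzyloxy)phenylmagnesium bromide 18 (not isolated)
Conditions: 17, Mg, THF, rt; then 16 (Grignard reagent 3.5 equiv), THF, 0 °C → rt; aq. NH4Cl
Reagents that add atoms: none
Why: In this Weinreb ketone synthesis the first equivalent of the Grignard reagent deprotonates the phenol and the second adds to the amide, whose magnesium-chelated tetrahedral adduct survives until work-up so that the reaction stops at the ketone.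

Step 11
Reactants: 19 α-benzyloxy aryl ketone
Product: 20 (1S,2R,3R)-2-(benzyloxy)-1-[4-(benzyloxy)phenyl]-3-[2-hydroxy-4,6-bis(benzyloxy)phenyl]-3-Fl-propan-1-ol (1,2-anti)
Conditions: Zn(BH4)2 (stock solution in Et2O), Et2O/CH2Cl2, −30 °C → 0 °C; aq. NH4Cl
Reagents that add atoms: none
Why: Chelation-controlled (Cram chelate) reduction, in which zinc ties the ketone oxygen to the C3 benzyloxy oxygen and hydride enters the five-membered chelate from the face away from the bulky diarylmethyl group on C3, should give the 1,2-anti alcohol with S configuration at the future C2.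

Step 12
Reactants: 20 anti alcohol
Product: 21 (2R,3R,4R)-3,5,7-tris(benzyloxy)-2-[4-(benzyloxy)phenyl]-4-Fl-chromane (2,3-cis, 3,4-trans)
Conditions: PPh3, DIAD, toluene/THF, 0 °C → rt
Reagents that add atoms: none
Why: Intramolecular Mitsunobu etherification, in which the O1 phenol displaces the benzylic oxyphosphonium group by SN2 (6-exo-tet), closes ring C with inversion at C2 and so turns the 1,2-anti alcohol into the 2,3-cis flavan with 2R configuration.

Step 13
Reactants: 21 silyl-protected dimer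
Product: 22 3'-hydroxy dimer (8'-bromo-octa-O-benzyl-epiafzelechin-(4β→6)-epicatechin)
Conditions: TBAF, AcOH, THF, rt
Reagents that add atoms: none
Why: Fluoride-induced cleavage of the silyl ether, buffered by acetic acid, frees the C3' hydroxyl alone, since every other oxygen is a benzyl ether.

Step 14
Reactants: 22 3'-hydroxy dimer; 23 3,4,5-tris(benzyloxy)benzoic acid
Product: 24 3'-O-[3,4,5-tris(benzyloxy)benzoyl] ester of 22
Conditions: DCC, DMAP (cat.), CH2Cl2, rt
Reagents that add atoms: none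
Why: Steglich esterification through the DMAP-acylpyridinium of the benzylated gallic acid acylates the single free hydroxyl, the axial C3' alcohol, with retention.

Step 15
Reactants: 24 fully protected gallate
Product: 25 epiafzelechin-(4β→6)-epicatechin 3'-O-gallate (target)
Conditions: H2 (1 atm), Pd(OH)2/C, Et3N (1.1 equiv), THF/MeOH/H2O, rt
Reagents that add atoms: none
Why: Catalytic hydrogenolysis cleaves the eleven benzyl ethers and the C8'–Br bond in one operation, with Et3N taking up the HBr so that the acid-labile C4–C6' bond and the gallate ester stay intact and no stereocentre is touched.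

**Compound list**
1 | (−)-epicatechin, (2R,3R)-2-(3,4-dihydroxyphenyl)chromane-3,5,7-triol | O[C@@H]1Cc2c(O)cc(O)cc2O[C@@H]1c1ccc(O)c(O)c1 | starting material
2 | (2R,3R)-5,7-bis(benzyloxy)-2-[3,4-bis(benzyloxy)phenyl]chroman-3-ol | O[C@@H]1Cc2c(OCc3ccccc3)cc(OCc3ccccc3)cc2O[C@@H]1c1ccc(OCc2ccccc2)c(OCc2ccccc2)c1 | intermediate
3 | (2R,3R)-5,7-bis(benzyloxy)-2-[3,4-bis(benzyloxy)phenyl]-3-[(tert-butyldimethylsilyl)oxy]chromane | CC(C)(C)[Si](C)(C)O[C@@H]1Cc2c(OCc3ccccc3)cc(OCc3ccccc3)cc2O[C@@H]1c1ccc(OCc2ccccc2)c(OCc2ccccc2)c1 | intermediate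
4 | (2R,3R)-8-bromo-5,7-bis(benzyloxy)-2-[3,4-bis(benzyloxy)phenyl]-3-[(tert-butyldimethylsilyl)oxy]chromane (Fl–H) | CC(C)(C)[Si](C)(C)O[C@@H]1Cc2c(c(Br)c(OCc3ccccc3)cc2OCc3ccccc3)O[C@@H]1c1ccc(OCc2ccccc2)c(OCc2ccccc2)c1 | intermediate
5 | (2R,3R)-8-bromo-6-iodo-5,7-bis(benzyloxy)-2-[3,4-bis(benzyloxy)phenyl]-3-[(tert-butyldimethylsilyl)oxy]chromane (Fl–I) | CC(C)(C)[Si](C)(C)O[C@@H]1Cc2c(c(Br)c(OCc3ccccc3)c(I)c2OCc3ccccc3)O[C@@H]1c1ccc(OCc2ccccc2)c(OCc2ccccc2)c1 | intermediate
6 | 2,4,6-trihydroxybenzaldehyde | O=Cc1c(O)cc(O)cc1O | starting material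
7 | 2,4-bis(benzyloxy)-6-hydroxybenzaldehyde | O=Cc1c(O)cc(OCc2ccccc2)cc1OCc1ccccc1 | intermediate
8 | sodium 3,5-bis(benzyloxy)-2-formylphenolate | [Na+].[O-]c1cc(OCc2ccccc2)cc(OCc2ccccc2)c1C=O | intermediate (not isolated)
9 | Fl–MgCl, the C6'-chloromagnesium derivative of 5 | CC(C)(C)[Si](C)(C)O[C@@H]1Cc2c(c(Br)c(OCc3ccccc3)c([Mg]Cl)c2OCc3ccccc3)O[C@@H]1c1ccc(OCc2ccccc2)c(OCc2ccccc2)c1 | intermediate (not isolated)
10 | Fl–CH(OH)–[2-hydroxy-4,6-bis(benzyloxy)phenyl], both epimers at the carbinol carbon (future C4) | CC(C)(C)[Si](C)(C)O[C@@H]1Cc2c(c(Br)c(OCc3ccccc3)c(C(O)c3c(O)cc(OCc4ccccc4)cc3OCc3ccccc3)c2OCc3ccccc3)O[C@@H]1c1ccc(OCc2ccccc2)c(OCc2ccccc2)c1 | intermediate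
11 | 3,5-bis(benzyloxy)-2-[Fl(4-methylbenzenesulfonyl)methyl]phenol, both epimers at the sulfonyl-bearing carbon | CC(C)(C)[Si](C)(C)O[C@@H]1Cc2c(c(Br)c(OCc3ccccc3)c(C(c3c(O)cc(OCc4ccccc4)cc3OCc3ccccc3)S(=O)(=O)c3ccc(C)cc3)c2OCc3ccccc3)O[C@@H]1c1ccc(OCc2ccccc2)c(OCc2ccccc2)c1 | intermediate (key-step precursor)
12 | benzyloxyacetic acid | OC(=O)COCc1ccccc1 | starting material
13 | benzyloxyacetic pivalic anhydride | CC(C)(C)C(=O)OC(=O)COCc1ccccc1 | intermediate (not isolated)
14 | 3,5-bis(benzyloxy)-6-(Fl-methylidene)cyclohexa-2,4-dien-1-one (o-quinone methide, alkene geometry open) | O=C1C=C(OCc2ccccc2)C=C(OCc2ccccc2)C1=Cc1c(OCc3ccccc3)c2C[C@@H](O[Si](C)(C)C(C)(C)C)[C@@H](c3ccc(OCc4ccccc4)c(OCc4ccccc4)c3)Oc2c(Br)c1OCc1ccccc1 | intermediate (not isolated)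
15 | (3R,4R)-3,5,7-tris(benzyloxy)-4-Fl-3,4-dihydro-2H-chromen-2-one (3,4-trans) | CC(C)(C)[Si](C)(C)O[C@@H]1Cc2c(c(Br)c(OCc3ccccc3)c([C@H]3c4c(OCc5ccccc5)cc(OCc5ccccc5)cc4OC(=O)[C@@H]3OCc3ccccc3)c2OCc3ccccc3)O[C@@H]1c1ccc(OCc2ccccc2)c(OCc2ccccc2)c1 | intermediate (key-step product)
16 | (2R,3R)-2-(benzyloxy)-3-[2-hydroxy-4,6-bis(benzyloxy)phenyl]-3-Fl-N-methoxy-N-methylpropanamide | CC(C)(C)[Si](C)(C)O[C@@H]1Cc2c(c(Br)c(OCc3ccccc3)c([C@@H](c3c(O)cc(OCc4ccccc4)cc3OCc3ccccc3)[C@@H](OCc3ccccc3)C(=O)N(C)OC)c2OCc3ccccc3)O[C@@H]1c1ccc(OCc2ccccc2)c(OCc2ccccc2)c1 | intermediate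
17 | 1-(benzyloxy)-4-bromobenzene | Brc1ccc(OCc2ccccc2)cc1 | starting material
18 | 4-(benzyloxy)phenylmagnesium bromide | Br[Mg]c1ccc(OCc2ccccc2)cc1 | intermediate (not isolated)
19 | (2R,3R)-2-(benzyloxy)-1-[4-(benzyloxy)phenyl]-3-[2-hydroxy-4,6-bis(benzyloxy)phenyl]-3-Fl-propan-1-one | CC(C)(C)[Si](C)(C)O[C@@H]1Cc2c(c(Br)c(OCc3ccccc3)c([C@@H](c3c(O)cc(OCc4ccccc4)cc3OCc3ccccc3)[C@@H](OCc3ccccc3)C(=O)c3ccc(OCc4ccccc4)cc3)c2OCc3ccccc3)O[C@@H]1c1ccc(OCc2ccccc2)c(OCc2ccccc2)c1 | intermediate
20 | (1S,2R,3R)-2-(benzyloxy)-1-[4-(benzyloxy)phenyl]-3-[2-hydroxy-4,6-bis(benzyloxy)phenyl]-3-Fl-propan-1-ol (1,2-anti) | CC(C)(C)[Si](C)(C)O[C@@H]1Cc2c(c(Br)c(OCc3ccccc3)c([C@@H](c3c(O)cc(OCc4ccccc4)cc3OCc3ccccc3)[C@@H](OCc3ccccc3)[C@@H](O)c3ccc(OCc4ccccc4)cc3)c2OCc3ccccc3)O[C@@H]1c1ccc(OCc2ccccc2)c(OCc2ccccc2)c1 | intermediate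
21 | (2R,3R,4R)-3,5,7-tris(benzyloxy)-2-[4-(benzyloxy)phenyl]-4-Fl-chromane (2,3-cis, 3,4-trans) | CC(C)(C)[Si](C)(C)O[C@@H]1Cc2c(c(Br)c(OCc3ccccc3)c([C@H]3c4c(OCc5ccccc5)cc(OCc5ccccc5)cc4O[C@H](c4ccc(OCc5ccccc5)cc4)[C@@H]3OCc3ccccc3)c2OCc3ccccc3)O[C@@H]1c1ccc(OCc2ccccc2)c(OCc2ccccc2)c1 | intermediate
22 | desilylated 21: (2R,3R)-8-bromo-5,7-bis(benzyloxy)-2-[3,4-bis(benzyloxy)phenyl]-6-{(2R,3R,4R)-3,5,7-tris(benzyloxy)-2-[4-(benzyloxy)phenyl]chroman-4-yl}chroman-3-ol | O[C@@H]1Cc2c(c(Br)c(OCc3ccccc3)c([C@H]3c4c(OCc5ccccc5)cc(OCc5ccccc5)cc4O[C@H](c4ccc(OCc5ccccc5)cc4)[C@@H]3OCc3ccccc3)c2OCc3ccccc3)O[C@@H]1c1ccc(OCc2ccccc2)c(OCc2ccccc2)c1 | intermediate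
23 | 3,4,5-tris(benzyloxy)benzoic acid | OC(=O)c1cc(OCc2ccccc2)c(OCc2ccccc2)c(OCc2ccccc2)c1 | starting material
24 | 3'-O-[3,4,5-tris(benzyloxy)benzoyl] ester of 22 | O=C(O[C@@H]1Cc2c(c(Br)c(OCc3ccccc3)c([C@H]3c4c(OCc5ccccc5)cc(OCc5ccccc5)cc4O[C@H](c4ccc(OCc5ccccc5)cc4)[C@@H]3OCc3ccccc3)c2OCc3ccccc3)O[C@@H]1c1ccc(OCc2ccccc2)c(OCc2ccccc2)c1)c1cc(OCc2ccccc2)c(OCc2ccccc2)c(OCc2ccccc2)c1 | intermediate
25 | epiafzelechin-(4β→6)-epicatechin 3'-O-gallate: (2R,3R)-2-(3,4-dihydroxyphenyl)-5,7-dihydroxy-6-[(2R,3R,4S)-3,5,7-trihydroxy-2-(4-hydroxyphenyl)chroman-4-yl]chroman-3-yl 3,4,5-trihydroxybenzoate | O=C(O[C@@H]1Cc2c(cc(O)c([C@H]3c4c(O)cc(O)cc4O[C@H](c4ccc(O)cc4)[C@@H]3O)c2O)O[C@@H]1c1ccc(O)c(O)c1)c1cc(O)c(O)c(O)c1 | target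

**Count**
Total steps: 15. Longest linear sequence: 14 steps (steps 1–4 and 6–15, from (−)-epicatechin); step 5 is a one-step branch.

**Steps most likely to fail**

Step 8. The ammonium enolate may fail to reach a methide carbon flanked by the two ortho benzyloxy groups of ring D and the C5 benzyloxy group. It may also add with poor facial selectivity at C4, or acylation of the phenol may outrun formation of the quinone methide. The fallback sets out from carbinol 10, gives up catalyst control and returns at 15. Sc(OTf)3 (5 mol%) in CH2Cl2 at −40 °C ionises 10 to the diarylmethyl cation, the protonated form of 14. This is intercepted in a Mukaiyama-type addition by [2-(benzyloxy)-1-methoxyethenyl]oxytrimethylsilane to give methyl 2-(benzyloxy)-3-Fl-3-[2-hydroxy-4,6-bis(benzyloxy)phenyl]propanoate F1 as a mixture at C3 and C4. PPTS in warm toluene lactonises it with loss of methanol, and DBU then equilibrates C3. This should leave the two 3,4-trans lactones, 15 and its (3S,4S) isomer F2, which are diastereomers because of the lower unit and would be separated by chromatography. Lactone 15 rejoins the route at step 9.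

Step 6. Addition of a di-ortho-substituted arylmagnesium to an electron-rich, deprotonated salicylaldehyde may be slow, so that protonation of the aryl-metal back to 4 dominates. The fallback sets out from bromide 4 and aldehyde 7 and returns at sulfone 11. Compound 4, whose C6' is the only free nucleophilic position of ring D, is condensed with 7 and p-toluenesulfinic acid under camphorsulfonic acid catalysis in CH2Cl2, a three-component Friedel–Crafts-type sulfonylalkylation of an electron-rich arene. Carbinol 10, formed in passing, ionises and is captured by sulfinate, so steps 4, 6 and 7 fall away and no compound outside the list arises (F0).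

Step 12. The oxyphosphonium group sits on a carbon benzylic to a 4-benzyloxyphenyl ring. Ionisation there (SN1) would erode the inversion and lead to the 2,3-trans flavan, or to an enol ether by elimination. The fallback sets out from Weinreb amide 16, removes the para donor during ring closure and returns at 21. Commercial 4-iodophenyl 4-methylbenzenesulfonate and iPrMgCl·LiCl (THF, −20 °C) give 4-(tosyloxy)phenylmagnesium chloride F3, which converts 16 into the (2R,3R) aryl ketone with a 4-(tosyloxy)phenyl group F4. Zn(BH4)2 reduces it under chelation control to the (1S,2R,3R) anti alcohol F5. Mitsunobu closure (PPh3, DIAD), now on a benzylic carbon without a lone-pair donor, should proceed by clean SN2 to the 2,3-cis flavan B-ring tosylate F6. KOH in MeOH/THF at 60 °C cleaves the sulfonate to the B-ring phenol F7, and BnBr/K2CO3 in DMF benzylates it to give 21.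

**Further compounds**
F1 | step 8 | methyl 2-(benzyloxy)-3-Fl-3-[2-hydroxy-4,6-bis(benzyloxy)phenyl]propanoate (mixture at C2 and C3 of the chain) | CC(C)(C)[Si](C)(C)O[C@@H]1Cc2c(c(Br)c(OCc3ccccc3)c(C(c3c(O)cc(OCc4ccccc4)cc3OCc3ccccc3)C(OCc3ccccc3)C(=O)OC)c2OCc3ccccc3)O[C@@H]1c1ccc(OCc2ccccc2)c(OCc2ccccc2)c1
F2 | step 8 | (3S,4S)-3,5,7-tris(benzyloxy)-4-Fl-3,4-dihydro-2H-chromen-2-one (3,4-trans diastereomer of 15) | CC(C)(C)[Si](C)(C)O[C@@H]1Cc2c(c(Br)c(OCc3ccccc3)c([C@@H]3c4c(OCc5ccccc5)cc(OCc5ccccc5)cc4OC(=O)[C@H]3OCc3ccccc3)c2OCc3ccccc3)O[C@@H]1c1ccc(OCc2ccccc2)c(OCc2ccccc2)c1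
F0 | step 6 | none | none
F3 | step 12 | 4-(tosyloxy)phenylmagnesium chloride | Cc1ccc(cc1)S(=O)(=O)Oc1ccc([Mg]Cl)cc1
F4 | step 12 | (2R,3R)-2-(benzyloxy)-3-[2-hydroxy-4,6-bis(benzyloxy)phenyl]-3-Fl-1-[4-(tosyloxy)phenyl]propan-1-one | CC(C)(C)[Si](C)(C)O[C@@H]1Cc2c(c(Br)c(OCc3ccccc3)c([C@@H](c3c(O)cc(OCc4ccccc4)cc3OCc3ccccc3)[C@@H](OCc3ccccc3)C(=O)c3ccc(OS(=O)(=O)c4ccc(C)cc4)cc3)c2OCc3ccccc3)O[C@@H]1c1ccc(OCc2ccccc2)c(OCc2ccccc2)c1
F5 | step 12 | (1S,2R,3R)-2-(benzyloxy)-3-[2-hydroxy-4,6-bis(benzyloxy)phenyl]-3-Fl-1-[4-(tosyloxy)phenyl]propan-1-ol (1,2-anti) | CC(C)(C)[Si](C)(C)O[C@@H]1Cc2c(c(Br)c(OCc3ccccc3)c([C@@H](c3c(O)cc(OCc4ccccc4)cc3OCc3ccccc3)[C@@H](OCc3ccccc3)[C@@H](O)c3ccc(OS(=O)(=O)c4ccc(C)cc4)cc3)c2OCc3ccccc3)O[C@@H]1c1ccc(OCc2ccccc2)c(OCc2ccccc2)c1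
F6 | step 12 | (2R,3R,4R)-3,5,7-tris(benzyloxy)-4-Fl-2-[4-(tosyloxy)phenyl]chromane (2,3-cis, 3,4-trans) | CC(C)(C)[Si](C)(C)O[C@@H]1Cc2c(c(Br)c(OCc3ccccc3)c([C@H]3c4c(OCc5ccccc5)cc(OCc5ccccc5)cc4O[C@H](c4ccc(OS(=O)(=O)c5ccc(C)cc5)cc4)[C@@H]3OCc3ccccc3)c2OCc3ccccc3)O[C@@H]1c1ccc(OCc2ccccc2)c(OCc2ccccc2)c1
F7 | step 12 | (2R,3R,4R)-3,5,7-tris(benzyloxy)-4-Fl-2-(4-hydroxyphenyl)chromane | CC(C)(C)[Si](C)(C)O[C@@H]1Cc2c(c(Br)c(OCc3ccccc3)c([C@H]3c4c(OCc5ccccc5)cc(OCc5ccccc5)cc4O[C@H](c4ccc(O)cc4)[C@@H]3OCc3ccccc3)c2OCc3ccccc3)O[C@@H]1c1ccc(OCc2ccccc2)c(OCc2ccccc2)c1
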